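The 17-membered ring is opened at the diaryl ether bond joining the ring A oxygen to ring C. In ring C, the aryloxy-bearing carbon C-6 lies next to the C-1 hydroxyl of the catechol and is meta to C-4, which holds the CH2CH2 bridge; once the catechol is oxidised to its ortho-quinone, C-6 ends a vinylogous (1,6) acceptor. Capture of that quinone by the para-phenol oxygen of ring A should make the C–O bond, close the macrocycle and regenerate the catechol in one operation. The precursor is an open-chain bis-bibenzyl with a free ring A phenol, a free ring C catechol and ring B as its methyl ether, built by two Wittig olefinations around one SNAr diaryl ether.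

Key step: step 7

Remark on the chemistry: ring C is numbered as a catechol (OH at C-1 and C-2, bridge at C-4, aryloxy at C-6). Benzylic chlorides 1 and 8 are taken as purchasable, and the stilbenes 5, 7 and 11 are carried as E/Z mixtures because step 6 erases the geometry. No blocking group is placed on ring C, since a halogen at the competing quinone carbons would be lost in the hydrogenolysis and would itself invite addition–elimination.

Step 1
Reactants: 1 4-(benzyloxy)benzyl chloride
Product: 2 [4-(benzyloxy)benzyl]triphenylphosphonium chloride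
Conditions: PPh3 (1.05 equiv), toluene, reflux
Reagents that add atoms: triphenylphosphine, c1ccc(cc1)P(c1ccccc1)c1ccccc1
Why: SN2 quaternisation of triphenylphosphine by an activated benzylic chloride, with the salt expected to precipitate from toluene.

Step 2
Reactants: 2 [4-(benzyloxy)benzyl]triphenylphosphonium chloride; 3 o-vanillin (2-hydroxy-3-methoxybenzaldehyde)
Product: 5 2-[2-(4-benzyloxyphenyl)ethenyl]-6-methoxyphenol (E/Z mixture), via ring A ylide 4 (not isolated)
Conditions: KOtBu (2.3 equiv), THF, 0 °C to rt; aq. NH4Cl
Reagents that add atoms: none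
Why: Wittig olefination with a semi-stabilised benzylic ylide, in which the extra equivalent of base holds the phenol as its phenoxide so that it cannot quench the ylide.

Step 3
Reactants: 5 2-[2-(4-benzyloxyphenyl)ethenyl]-6-methoxyphenol; 6 2-fluorobenzaldehyde
Product: 7 2-{2-[2-(4-benzyloxyphenyl)ethenyl]-6-methoxyphenoxy}benzaldehyde (E/Z mixture)
Conditions: K2CO3 (2 equiv), DMF, 120 °C
Reagents that add atoms: none
Why: SNAr (addition–elimination) of the phenoxide on a fluoroarene activated by its ortho-formyl group, which the benzyl ether and the stilbene should tolerate.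

Step 4
Reactants: 8 3,4-bis(benzyloxy)benzyl chloride
Product: 9 [3,4-bis(benzyloxy)benzyl]triphenylphosphonium chloride
Conditions: PPh3 (1.05 equiv), toluene, reflux
Reagents that add atoms: triphenylphosphine, c1ccc(cc1)P(c1ccccc1)c1ccccc1
Why: SN2 quaternisation of triphenylphosphine by an electron-rich benzylic chloride.

Step 5
Reactants: 7 2-{2-[2-(4-benzyloxyphenyl)ethenyl]-6-methoxyphenoxy}benzaldehyde; 9 [3,4-bis(benzyloxy)benzyl]triphenylphosphonium chloride
Product: 11 1-{2-[3,4-bis(benzyloxy)phenyl]ethenyl}-2-{2-[2-(4-benzyloxyphenyl)ethenyl]-6-methoxyphenoxy}benzene (alkene isomer mixture), via ring C ylide 10 (not isolated)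
Conditions: KOtBu (1.2 equiv), THF, 0 °C to rt
Reagents that add atoms: none
Why: Wittig olefination of a non-enolisable aryl aldehyde with a semi-stabilised ylide, completing the carbon skeleton of the open chain.

Step 6
Reactants: 11 1-{2-[3,4-bis(benzyloxy)phenyl]ethenyl}-2-{2-[2-(4-benzyloxyphenyl)ethenyl]-6-methoxyphenoxy}benzene
Product: 12 4-[2-(2-{2-[2-(4-hydroxyphenyl)ethyl]-6-methoxyphenoxy}phenyl)ethyl]benzene-1,2-diol (open-chain catechol phenol)
Conditions: H2 (1 atm), 10% Pd/C, EtOAc–MeOH, rt; filtered and concentrated under argon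
Reagents that add atoms: none
Why: Catalytic hydrogenation should saturate both stilbene double bonds and hydrogenolyse the three benzyl ethers in one operation, while the methyl ether and the diaryl ether are inert.

Step 7
Reactants: 12 4-[2-(2-{2-[2-(4-hydroxyphenyl)ethyl]-6-methoxyphenoxy}phenyl)ethyl]benzene-1,2-diol
Product: 14 macrocyclic catechol ring B methyl ether, via ortho-quinone 13 (not isolated)
Conditions: Ag2O (1.1 equiv), 4 Å MS, dry MeCN, 1 mM, 0 °C, dark, argon; then Cs2CO3 (0.2 equiv), 0 °C to rt
Reagents that add atoms: none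
Why: Proposed new method: Ag2O should dehydrogenate the ring C catechol of 12 to the 4-alkyl-ortho-quinone 13, the ring A phenoxide formed by the catalytic carbonate should then add to C-6, the far end of the O=C2–C3=C4–C5=C6 vinylogous acceptor, and enolisation of the adduct should return an aromatic catechol, so that the net change is a dehydrogenative C–O coupling. The closest known reaction types are the 1,6-addition of thiols to 4-alkyl-ortho-quinones at this same carbon and oxidative phenol macrocyclisations to diaryl ethers, whereas addition of a tethered phenol oxygen at this position of an ortho-quinone is not established. The 17-membered ring closes by intramolecular oxygen-to-carbon conjugate addition on a ring sp2 carbon, formally 17-endo-trig, run at about 1 mM so that ring closure can outrun intermolecular coupling. No stereocentre is formed. Chemoselectivity is needed and should come from the catechol being far easier to oxidise than the lone phenol of ring A or the anisole-type ring B, and from the ring B oxygen being methylated so that only one oxygen nucleophile is present. Regioselectivity among C-3, C-5 and C-6 is also needed: C-3 and C-5 both adjoin the alkylated C-4 and would give a tighter 16-membered ring, whereas C-6 is unhindered and is the carbon that the para-linked ring A oxygen reaches in the 17-membered ring.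

Step 8
Reactants: 14 macrocyclic catechol ring B methyl ether
Product: 15 CNP0290892.0 (target)
Conditions: BBr3 (6 equiv), CH2Cl2, −78 °C to rt; ice-water quench
Reagents that add atoms: none
Why: Lewis acid cleavage of the single aryl methyl ether by BBr3 (demethylation through the aryloxyborane, hydrolysed on quench), under which diaryl ethers do not cleave and the catechol is only held temporarily as a borate.

Compound list
1 | 4-(benzyloxy)benzyl chloride | ClCc1ccc(OCc2ccccc2)cc1 | starting material
2 | [4-(benzyloxy)benzyl]triphenylphosphonium chloride | [Cl-].c1ccc(cc1)[P+](Cc1ccc(OCc2ccccc2)cc1)(c1ccccc1)c1ccccc1 | intermediate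
3 | o-vanillin (2-hydroxy-3-methoxybenzaldehyde) | COc1cccc(C=O)c1O | starting material
4 | ring A ylide, [4-(benzyloxy)benzylidene]triphenylphosphorane | c1ccc(cc1)P(=Cc1ccc(OCc2ccccc2)cc1)(c1ccccc1)c1ccccc1 | intermediate
5 | 2-[2-(4-benzyloxyphenyl)ethenyl]-6-methoxyphenol, E/Z mixture | COc1cccc(C=Cc2ccc(OCc3ccccc3)cc2)c1O | intermediate
6 | 2-fluorobenzaldehyde | O=Cc1ccccc1F | starting material
7 | 2-{2-[2-(4-benzyloxyphenyl)ethenyl]-6-methoxyphenoxy}benzaldehyde, E/Z mixture | COc1cccc(C=Cc2ccc(OCc3ccccc3)cc2)c1Oc1ccccc1C=O | intermediate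
8 | 3,4-bis(benzyloxy)benzyl chloride | ClCc1ccc(OCc2ccccc2)c(OCc2ccccc2)c1 | starting material
9 | [3,4-bis(benzyloxy)benzyl]triphenylphosphonium chloride | [Cl-].c1ccc(cc1)[P+](Cc1ccc(OCc2ccccc2)c(OCc2ccccc2)c1)(c1ccccc1)c1ccccc1 | intermediate
10 | ring C ylide, [3,4-bis(benzyloxy)benzylidene]triphenylphosphorane | c1ccc(cc1)P(=Cc1ccc(OCc2ccccc2)c(OCc2ccccc2)c1)(c1ccccc1)c1ccccc1 | intermediate
11 | 1-{2-[3,4-bis(benzyloxy)phenyl]ethenyl}-2-{2-[2-(4-benzyloxyphenyl)ethenyl]-6-methoxyphenoxy}benzene, alkene isomer mixture | COc1cccc(C=Cc2ccc(OCc3ccccc3)cc2)c1Oc1ccccc1C=Cc1ccc(OCc2ccccc2)c(OCc2ccccc2)c1 | intermediate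
12 | 4-[2-(2-{2-[2-(4-hydroxyphenyl)ethyl]-6-methoxyphenoxy}phenyl)ethyl]benzene-1,2-diol (open-chain catechol phenol, ring B methyl ether) | Oc1ccc(cc1)CCc1cccc(OC)c1Oc1ccccc1CCc1ccc(O)c(O)c1 | intermediate
13 | 4-[2-(2-{2-[2-(4-hydroxyphenyl)ethyl]-6-methoxyphenoxy}phenyl)ethyl]cyclohexa-3,5-diene-1,2-dione (ring C ortho-quinone) | Oc1ccc(cc1)CCc1cccc(OC)c1Oc1ccccc1CCC1=CC(=O)C(=O)C=C1 | intermediate
14 | 17-membered macrocycle with ring C catechol (OH at C-1 and C-2, ring A oxygen at C-6, bridge at C-4) and ring B methyl ether | Oc1cc2cc(c1O)Oc1ccc(cc1)CCc1cccc(OC)c1Oc1ccccc1CC2 | intermediate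
15 | CNP0290892.0, the macrocycle with free ring B hydroxyl (no stereocentres) | Oc1cc2cc(c1O)Oc1ccc(cc1)CCc1cccc(O)c1Oc1ccccc1CC2 | target

Total step count: 8. Longest linear sequence: 7 steps (steps 1, 2, 3, 5, 6, 7, 8).

Steps most likely to fail

Step 7. Several processes could defeat the closure. The phenoxide may add at the wrong quinone carbon, above all the 1,4-position C-5 that oxygen and nitrogen nucleophiles normally choose. The quinone may tautomerise to a quinone methide through its benzylic CH2. Intermolecular coupling may compete, and the cyclised catechol may be re-oxidised by unreacted quinone. The fallback forms the same C–O bond by known copper chemistry; it sets out from aldehyde 7 and comes back to the route at target 15. Commercial 3-bromo-4,5-dimethoxybenzaldehyde would be reduced with NaBH4 to (3-bromo-4,5-dimethoxyphenyl)methanol F1. PPh3·HBr in refluxing MeCN would convert this into [(3-bromo-4,5-dimethoxyphenyl)methyl]triphenylphosphonium bromide F2. KOtBu would give (3-bromo-4,5-dimethoxybenzylidene)triphenylphosphorane F3, which would be condensed with 7 in a Wittig reaction to give the bromo bis-stilbene F4. Diimide (TsNHNH2, NaOAc, aqueous THF, reflux) would saturate both alkenes without touching the aryl bromide or the benzyl ether, giving the bromo bis-bibenzyl benzyl ether F5. BCl3 with pentamethylbenzene at −78 °C would remove only the ring A benzyl group to give the bromo phenol F6. An intramolecular Ullmann diaryl ether coupling (CuI, N,N-dimethylglycine, Cs2CO3, dioxane, 100 °C, high dilution) would close the ring to the macrocyclic trimethyl ether F7. BBr3 would then cleave all three methyl ethers to give 15.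

Step 3. Substitution at a phenoxide flanked by two ortho substituents may be slow, and the aldehyde may degrade under base at the temperature required. The fallback replaces SNAr by copper-catalysed O-arylation; it sets out from phenol 5 and comes back at aldehyde 7. Coupling of 5 with commercial 2-(2-bromophenyl)-1,3-dioxolane (CuI, picolinic acid, K3PO4, DMSO, 90 °C) would give 2-(2-{2-[2-(4-benzyloxyphenyl)ethenyl]-6-methoxyphenoxy}phenyl)-1,3-dioxolane F8. Hydrolysis of the acetal with aqueous HCl in THF would deliver 7.

Step 2. Olefination may stall because the phenoxide deactivates the neighbouring aldehyde and proton transfer consumes ylide. The fallback masks the phenol; it sets out from o-vanillin 3 and comes back at stilbene phenol 5. MOMCl with iPr2NEt in CH2Cl2 would give 3-methoxy-2-(methoxymethoxy)benzaldehyde F9. Wittig reaction with ylide 4 (from 2 and KOtBu) would give 1-[2-(4-benzyloxyphenyl)ethenyl]-3-methoxy-2-(methoxymethoxy)benzene F10. HCl in MeOH would remove the acetal protecting group to give 5.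

Further compounds
F1 | step 7 | (3-bromo-4,5-dimethoxyphenyl)methanol | COc1cc(CO)cc(Br)c1OC
F2 | step 7 | [(3-bromo-4,5-dimethoxyphenyl)methyl]triphenylphosphonium bromide | [Br-].COc1cc(C[P+](c2ccccc2)(c2ccccc2)c2ccccc2)cc(Br)c1OC
F3 | step 7 | (3-bromo-4,5-dimethoxybenzylidene)triphenylphosphorane | COc1cc(C=P(c2ccccc2)(c2ccccc2)c2ccccc2)cc(Br)c1OC
F4 | step 7 | 1-{2-[2-(4-benzyloxyphenyl)ethenyl]-6-methoxyphenoxy}-2-[2-(3-bromo-4,5-dimethoxyphenyl)ethenyl]benzene, alkene isomer mixture | COc1cccc(C=Cc2ccc(OCc3ccccc3)cc2)c1Oc1ccccc1C=Cc1cc(Br)c(OC)c(OC)c1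
F5 | step 7 | 1-{2-[2-(4-benzyloxyphenyl)ethyl]-6-methoxyphenoxy}-2-[2-(3-bromo-4,5-dimethoxyphenyl)ethyl]benzene | COc1cccc(CCc2ccc(OCc3ccccc3)cc2)c1Oc1ccccc1CCc1cc(Br)c(OC)c(OC)c1
F6 | step 7 | 4-[2-(2-{2-[2-(3-bromo-4,5-dimethoxyphenyl)ethyl]phenoxy}-3-methoxyphenyl)ethyl]phenol | COc1cccc(CCc2ccc(O)cc2)c1Oc1ccccc1CCc1cc(Br)c(OC)c(OC)c1
F7 | step 7 | tri-O-methyl ether of the target macrocycle | COc1cc2cc(c1OC)Oc1ccc(cc1)CCc1cccc(OC)c1Oc1ccccc1CC2
F8 | step 3 | 2-(2-{2-[2-(4-benzyloxyphenyl)ethenyl]-6-methoxyphenoxy}phenyl)-1,3-dioxolane, E/Z mixture | COc1cccc(C=Cc2ccc(OCc3ccccc3)cc2)c1Oc1ccccc1C1OCCO1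
F9 | step 2 | 3-methoxy-2-(methoxymethoxy)benzaldehyde | COCOc1c(OC)cccc1C=O
F10 | step 2 | 1-[2-(4-benzyloxyphenyl)ethenyl]-3-methoxy-2-(methoxymethoxy)benzene, E/Z mixture | COCOc1c(OC)cccc1C=Cc1ccc(OCc2ccccc2)cc1
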